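C1 is the stereogenic methine and C2 the adjacent CH2. Ring A is the 4-hydroxy-3-methoxyphenyl on C1. Ring B is the 2-hydroxy-3-methoxyphenyl on C1 with the styryl arm para to its OH. Ring C is the 2,4-dihydroxyphenyl on C2, and ring D the 3,5-dihydroxyphenyl of the stilbene.
Enabling feature: C1 is bonded to the ring B carbon next to the one that bears the ring B hydroxyl, so the unit O–C(ring B)–C(ring B)–C1 can be unmasked as an ortho-quinone methide with ring A on the methide carbon C1. C2 is benzylic to ring C, so with a temporary carboxyl group it becomes the nucleophilic α-carbon of a ring C arylacetate.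
Cuts, in retrosynthetic order: six O–MOM bonds; the ring B–vinyl bond (Heck); a C2–CO2H bond restored on C2; C1–C2 together with the lactone O–acyl bond (formal [4+2]); C1–S and C1–ring A (sulfinate exchange, Grignard addition).
Forward: rings A and B are joined at C1. Ring C arrives with C2 as the dihydrocoumarin closes, the only ring built. The lactone is then opened, its carbonyl carbon leaves as CO2, ring D is coupled last, and all phenols are freed.
Stereochemistry: C1 (S), the only stereocentre of the target, is set by a chiral isothiourea in the [4+2] step. The centre formed beside it at C2 disappears on decarboxylation, and the E-alkene comes from the Heck reaction.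

Key step: step 6

Assumption: the sense of induction in step 6 is assigned from the accepted face-shielding model of isothiourea-bound Z-enolates and the anti topicity they show towards s-cis oxadienes; it is to be confirmed on the lactone, and if the 4R series were found, the equally available (R)-catalyst would be used with no other change.

Step 1
Reactants: 1 4-bromo-2-methoxyphenol
Product: 2 4-bromo-2-methoxy-1-(methoxymethoxy)benzene
Conditions: MOMCl (1.3 equiv), iPr2NEt (1.6 equiv), CH2Cl2, 0 °C to rt
Reagents that add atoms: chloromethyl methyl ether (MOMCl), COCCl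
Why: Williamson-type O-alkylation of the phenol with the reactive α-chloro ether removes the only acidic proton of ring A ahead of the organomagnesium step and installs a group that leaves in the final acid treatment.

Step 2
Reactants: 2 4-bromo-2-methoxy-1-(methoxymethoxy)benzene; 3 5-bromo-2-hydroxy-3-methoxybenzaldehyde
Product: 5 4-bromo-2-{hydroxy[3-methoxy-4-(methoxymethoxy)phenyl]methyl}-6-methoxyphenol (racemic), via arylmagnesium bromide 4 (not isolated)
Conditions: 2 (2.3 equiv), Mg turnings, I2 (crystal), THF, 40 °C; then 3, THF, 0 °C to rt; sat. aq NH4Cl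
Reagents that add atoms: none
Why: Grignard addition to an aldehyde, the standard entry to ortho-hydroxybenzhydrols: one equivalent of 4 is spent on the phenol of 3 and the next adds to the formyl group, the C–Br bond of 3 does not exchange with an arylmagnesium bromide at this temperature, and the new carbinol centre may be racemic because it becomes planar in step 6.

Step 3
Reactants: 5 4-bromo-2-{hydroxy[3-methoxy-4-(methoxymethoxy)phenyl]methyl}-6-methoxyphenol
Product: 6 4-bromo-2-methoxy-6-{[3-methoxy-4-(methoxymethoxy)phenyl](4-methylbenzenesulfonyl)methyl}phenol (racemic sulfone)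
Conditions: p-TolSO2H (1.3 equiv), CH2Cl2, 0 °C to rt
Reagents that add atoms: p-toluenesulfinic acid, Cc1ccc(S(=O)O)cc1
Why: SN1-type exchange of an activated benzhydrol, in which the acidity of the sulfinic acid alone should ionise the carbinol (stabilised by the ortho-hydroxyl of ring B and the para-oxygen of ring A) and the soft sulfur of the sulfinate captures the cation to give a storable sulfone under conditions mild and water-poor enough for the aryl MOM ether.

Step 4
Reactants: 7 methyl 2-(2,4-dihydroxyphenyl)acetate
Product: 9 2-[2,4-bis(methoxymethoxy)phenyl]acetic acid, via bis-MOM methyl ester 8 (not isolated)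
Conditions: MOMCl (2.6 equiv), iPr2NEt (3 equiv), CH2Cl2, 0 °C to rt; aqueous wash, concentrate; then LiOH·H2O (3 equiv), THF/MeOH/H2O, rt; cold 0.5 M HCl to pH 4
Reagents that add atoms: chloromethyl methyl ether (MOMCl), COCCl; lithium hydroxide, [Li+].[OH-]
Why: Phenol O-alkylation followed by ester saponification, the methyl ester being chosen as starting point because it keeps the ortho-phenol from closing to a benzofuranone before it is capped, while MOM ethers are inert to LiOH and to a brief cold acidification.

Step 5
Reactants: 9 2-[2,4-bis(methoxymethoxy)phenyl]acetic acid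
Product: 10 4-nitrophenyl 2-[2,4-bis(methoxymethoxy)phenyl]acetate
Conditions: 4-nitrophenol (1.1 equiv), DCC (1.1 equiv), DMAP (5 mol %), CH2Cl2, 0 °C to rt
Reagents that add atoms: 4-nitrophenol, O=[N+]([O-])c1ccc(O)cc1
Why: Steglich-type carbodiimide esterification gives the activated aryl ester that can acylate an isothiourea, under near-neutral conditions that leave the MOM ethers alone and with little DMAP so that ketene formation from the acidic arylacetate stays small.

Step 6
Reactants: 6 racemic sulfone (ortho-quinone methide precursor); 10 4-nitrophenyl 2-[2,4-bis(methoxymethoxy)phenyl]acetate (1.3 equiv)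
Product: 13 (3S,4S)-6-bromo-3-[2,4-bis(methoxymethoxy)phenyl]-8-methoxy-4-[3-methoxy-4-(methoxymethoxy)phenyl]chroman-2-one (trans lactone), via ortho-quinone methide 11 (not isolated), via acylammonium enolate 12 (not isolated)
Conditions: (S)-benzotetramisole [(2S)-2-phenyl-2,3-dihydrobenzo[d]imidazo[2,1-b]thiazole] (10 mol %), Cs2CO3 (2.5 equiv), 4 Å molecular sieves, CH2Cl2, 0 °C to rt
Reagents that add atoms: none
Why: Cs2CO3 expels p-toluenesulfinate from 6 to release the E-configured ortho-quinone methide 11 (ring A anti to the ring carbonyl), while the catalyst is acylated by aryl ester 10 and deprotonated to the Z-enolate 12, held flat by its 1,5 O···S contact; the α-carbon of 12 adds to the methide carbon (C1–C2 bond), ring B re-aromatises and the resulting phenoxide displaces the catalyst from the acyl carbon. The closest known reaction type is the Lewis-base-catalysed (isothiourea or N-heterocyclic carbene) formal [4+2] Michael addition–lactonisation of C1 enolates with ortho-quinone methides released from 2-(sulfonylmethyl)phenols, which delivers 3,4-dihydrocoumarins. The one ring formed, the six-membered lactone, closes by 6-exo-trig acyl substitution at the acylammonium carbon, and this event also turns the catalyst over. C3 (C2 of the target) is set by the pseudo-axial phenyl group of the catalyst, which blocks one enolate face, and C4 (C1 of the target) by the compact transition state in which the methide oxygen lies over the acyl carbon and ring B stacks on the cationic heterocycle, so that one face of 11 is presented and the trans (3S,4S) lactone should result. The selectivity that matters is the enantiofacial one at the methide carbon, secured by the single E geometry of 11 (a Z-placed ring A would clash with the carbonyl oxygen) and by the slow heterogeneous release of 11, which keeps uncatalysed addition, reversible capture by sulfinate or 4-nitrophenoxide, and dimerisation in check. Base-induced epimerisation at C3 is harmless because that centre is erased in step 9, whereas C4 carries no acidic hydrogen.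

Step 7
Reactants: 13 trans lactone
Product: 15 methoxymethyl (2S,3S)-3-[5-bromo-3-methoxy-2-(methoxymethoxy)phenyl]-2-[2,4-bis(methoxymethoxy)phenyl]-3-[3-methoxy-4-(methoxymethoxy)phenyl]propanoate, via dipotassium salt 14 (not isolated)
Conditions: KOSiMe3 (2.2 equiv), THF, 0 °C; then MOMCl (3 equiv), 0 °C to rt
Reagents that add atoms: potassium trimethylsilanolate, C[Si](C)(C)[O-].[K+]; chloromethyl methyl ether (MOMCl), COCCl
Why: Anhydrous ester cleavage by silanolate (acyl attack on the aryl ester, then desilylation of the silyl ester by the second equivalent) gives the phenoxide–carboxylate dianion, which can neither relactonise nor undergo retro-Michael cleavage because a carboxylate is no acylating agent and cannot stabilise a departing α-carbanion, and double O-alkylation with MOMCl then fixes the open form without touching C1.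

Step 8
Reactants: 15 MOM ester
Product: 16 (2S,3S)-3-[5-bromo-3-methoxy-2-(methoxymethoxy)phenyl]-2-[2,4-bis(methoxymethoxy)phenyl]-3-[3-methoxy-4-(methoxymethoxy)phenyl]propanoic acid (a C2 epimer is tolerated)
Conditions: LiOH·H2O (3 equiv), THF/MeOH/H2O, rt; cold 0.5 M HCl to pH 4
Reagents that add atoms: lithium hydroxide, [Li+].[OH-]
Why: Saponification of an acyloxymethyl ether, far more labile than an alkyl ester, frees the acid at room temperature, and with the ring B oxygen capped no phenoxide can trigger C1–C2 cleavage while epimerisation at C2 is of no consequence.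

Step 9
Reactants: 16 triarylpropanoic acid
Product: 17 5-bromo-1-{(1S)-2-[2,4-bis(methoxymethoxy)phenyl]-1-[3-methoxy-4-(methoxymethoxy)phenyl]ethyl}-3-methoxy-2-(methoxymethoxy)benzene
Conditions: 9-mesityl-10-phenylacridinium tetrafluoroborate (5 mol %), PhSSPh (10 mol %), iPr2NEt (20 mol %), CF3CH2OH/CH2Cl2 4:1, degassed, 450 nm LEDs, rt
Reagents that add atoms: none
Why: Photoredox hydrodecarboxylation (acridinium/disulfide dual catalysis), in which one-electron oxidation of the carboxylate, loss of CO2 to the ring C-stabilised benzylic radical at C2 and hydrogen-atom transfer from thiophenol formed in situ turn C2 into a CH2 group, while C1 never carries spin or charge and so keeps its configuration.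

Step 10
Reactants: 18 3,5-dihydroxybenzaldehyde
Product: 19 3,5-bis(methoxymethoxy)benzaldehyde
Conditions: MOMCl (2.6 equiv), iPr2NEt (3 equiv), CH2Cl2, 0 °C to rt
Reagents that add atoms: chloromethyl methyl ether (MOMCl), COCCl
Why: The same phenol O-alkylation as in step 1, the aldehyde being inert to MOMCl and amine base.

Step 11
Reactants: 19 3,5-bis(methoxymethoxy)benzaldehyde
Product: 20 1-ethenyl-3,5-bis(methoxymethoxy)benzene
Conditions: Ph3PCH3Br (1.3 equiv), KOtBu (1.25 equiv), THF, 0 °C to rt
Reagents that add atoms: methyltriphenylphosphonium bromide, C[P+](c1ccccc1)(c1ccccc1)c1ccccc1.[Br-]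
Why: Wittig methylenation with the non-stabilised ylide converts the non-enolisable aldehyde into the terminal styrene, and no alkene geometry is at stake.

Step 12
Reactants: 17 aryl bromide; 20 1-ethenyl-3,5-bis(methoxymethoxy)benzene (1.3 equiv)
Product: 21 hexa-MOM ether of the target, (S) at C1 and E at the alkene
Conditions: Pd2(dba)3 (2.5 mol %), P(t-Bu)3·HBF4 (10 mol %), Cy2NMe (1.5 equiv), 1,4-dioxane, 80 °C
Reagents that add atoms: none
Why: Mizoroki–Heck reaction, in which the bulky electron-rich phosphine lets zerovalent palladium insert into the electron-rich but unhindered C–Br bond of ring B, syn insertion at the terminal styrene carbon and syn β-hydride elimination give the E-stilbene, and the amine base is far too weak to deprotonate C1–H.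

Step 13
Reactants: 21 hexa-MOM ether
Product: 22 4-{(2S)-2-{5-[(E)-2-(3,5-dihydroxyphenyl)ethenyl]-2-hydroxy-3-methoxyphenyl}-2-(4-hydroxy-3-methoxyphenyl)ethyl}benzene-1,3-diol (CNP0254096.1)
Conditions: HCl (ca. 1.25 M in MeOH), MeOH/THF, rt to 40 °C, argon, dark
Reagents that add atoms: none
Why: Acid-catalysed acetal exchange removes all six MOM groups, methanol trapping each formaldehyde unit as its dimethyl acetal so that it cannot attack the resorcinol rings, while the two aryl methyl ethers, the E-alkene and the non-ionisable C1–H centre should be unaffected by dilute acid.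

Compound list
1 | 4-bromo-2-methoxyphenol | COc1cc(Br)ccc1O | starting material
2 | 4-bromo-2-methoxy-1-(methoxymethoxy)benzene | COCOc1ccc(Br)cc1OC | intermediate
3 | 5-bromo-2-hydroxy-3-methoxybenzaldehyde | COc1cc(Br)cc(C=O)c1O | starting material
4 | [3-methoxy-4-(methoxymethoxy)phenyl]magnesium bromide (not isolated) | COCOc1ccc([Mg]Br)cc1OC | intermediate
5 | 4-bromo-2-{hydroxy[3-methoxy-4-(methoxymethoxy)phenyl]methyl}-6-methoxyphenol (racemic) | COCOc1ccc(C(O)c2cc(Br)cc(OC)c2O)cc1OC | intermediate
6 | 4-bromo-2-methoxy-6-{[3-methoxy-4-(methoxymethoxy)phenyl](4-methylbenzenesulfonyl)methyl}phenol (racemic) | COc1cc(C(c2cc(Br)cc(OC)c2O)S(=O)(=O)c2ccc(C)cc2)ccc1OCOC | intermediate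
7 | methyl 2-(2,4-dihydroxyphenyl)acetate | COC(=O)Cc1ccc(O)cc1O | starting material
8 | methyl 2-[2,4-bis(methoxymethoxy)phenyl]acetate (not isolated) | COCOc1ccc(CC(=O)OC)c(OCOC)c1 | intermediate
9 | 2-[2,4-bis(methoxymethoxy)phenyl]acetic acid | COCOc1ccc(CC(=O)O)c(OCOC)c1 | intermediate
10 | 4-nitrophenyl 2-[2,4-bis(methoxymethoxy)phenyl]acetate | COCOc1ccc(CC(=O)Oc2ccc([N+](=O)[O-])cc2)c(OCOC)c1 | intermediate
11 | (6E)-4-bromo-2-methoxy-6-{[3-methoxy-4-(methoxymethoxy)phenyl]methylidene}cyclohexa-2,4-dien-1-one, the ring B ortho-quinone methide (not isolated) | COc1cc(/C=C2\C=C(Br)C=C(OC)C2=O)ccc1OCOC | intermediate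
12 | Z-enolate of the N-[2,4-bis(methoxymethoxy)phenylacetyl] (S)-benzotetramisolium ion (zwitterion, not isolated) | COCOc1ccc(/C=C(\[O-])[N+]2=C3Sc4ccccc4N3C[C@@H]2c2ccccc2)c(OCOC)c1 | intermediate
13 | (3S,4S)-6-bromo-3-[2,4-bis(methoxymethoxy)phenyl]-8-methoxy-4-[3-methoxy-4-(methoxymethoxy)phenyl]chroman-2-one (trans) | COc1cc([C@H]2c3cc(Br)cc(OC)c3OC(=O)[C@@H]2c2ccc(OCOC)cc2OCOC)ccc1OCOC | intermediate
14 | dipotassium (2S,3S)-3-(5-bromo-3-methoxy-2-oxidophenyl)-2-[2,4-bis(methoxymethoxy)phenyl]-3-[3-methoxy-4-(methoxymethoxy)phenyl]propanoate (not isolated) | COc1cc([C@H]([C@H](C(=O)[O-])c2ccc(OCOC)cc2OCOC)c2cc(Br)cc(OC)c2[O-])ccc1OCOC.[K+].[K+] | intermediate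
15 | methoxymethyl (2S,3S)-3-[5-bromo-3-methoxy-2-(methoxymethoxy)phenyl]-2-[2,4-bis(methoxymethoxy)phenyl]-3-[3-methoxy-4-(methoxymethoxy)phenyl]propanoate | COc1cc([C@H]([C@H](C(=O)OCOC)c2ccc(OCOC)cc2OCOC)c2cc(Br)cc(OC)c2OCOC)ccc1OCOC | intermediate
16 | (2S,3S)-3-[5-bromo-3-methoxy-2-(methoxymethoxy)phenyl]-2-[2,4-bis(methoxymethoxy)phenyl]-3-[3-methoxy-4-(methoxymethoxy)phenyl]propanoic acid | COc1cc([C@H]([C@H](C(=O)O)c2ccc(OCOC)cc2OCOC)c2cc(Br)cc(OC)c2OCOC)ccc1OCOC | intermediate
17 | 5-bromo-1-{(1S)-2-[2,4-bis(methoxymethoxy)phenyl]-1-[3-methoxy-4-(methoxymethoxy)phenyl]ethyl}-3-methoxy-2-(methoxymethoxy)benzene | COc1cc([C@H](Cc2ccc(OCOC)cc2OCOC)c2cc(Br)cc(OC)c2OCOC)ccc1OCOC | intermediate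
18 | 3,5-dihydroxybenzaldehyde | O=Cc1cc(O)cc(O)c1 | starting material
19 | 3,5-bis(methoxymethoxy)benzaldehyde | COCOc1cc(C=O)cc(OCOC)c1 | intermediate
20 | 1-ethenyl-3,5-bis(methoxymethoxy)benzene | C=Cc1cc(OCOC)cc(OCOC)c1 | intermediate
21 | hexa-MOM ether of the target: 17 with Br replaced by an (E)-2-[3,5-bis(methoxymethoxy)phenyl]ethenyl group, C1 (S) | COc1cc([C@H](Cc2ccc(OCOC)cc2OCOC)c2cc(/C=C/c3cc(OCOC)cc(OCOC)c3)cc(OC)c2OCOC)ccc1OCOC | intermediate
22 | 4-{(2S)-2-{5-[(E)-2-(3,5-dihydroxyphenyl)ethenyl]-2-hydroxy-3-methoxyphenyl}-2-(4-hydroxy-3-methoxyphenyl)ethyl}benzene-1,3-diol | COc1cc([C@H](Cc2ccc(O)cc2O)c2cc(/C=C/c3cc(O)cc(O)c3)cc(OC)c2O)ccc1O | target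

Total step count: 13.
Longest linear sequence: 9 steps (1, 2, 3, 6, 7, 8, 9, 12, 13).

Steps most likely to fail

Step 6. Facial discrimination at the methide carbon may be insufficient, or it may be eroded by reversible addition under the basic conditions. The fallback replaces reliance on catalyst control by classical resolution, using the carboxyl group that the molecule carries anyway as the handle. It sets out from acid 16 of unsatisfactory enantiomeric purity. This is combined with 1-phenylethylamine, of the sense that makes the wanted salt the less soluble one, in ethyl acetate/heptane to give the 1-phenylethylammonium salt of the (2S,3S)-acid F1. Fractional crystallisation, followed by partition between cold aqueous KHSO4 and ethyl acetate, returns enriched acid, and the route is rejoined at 16. The enantiomer of the amine is fixed in a first trial.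

Step 9. The excited acridinium may oxidise the electron-rich rings A to C in competition with the carboxylate, which would open the way to fragmentation of the C1–C2 bond. Bromine may also be lost by photoreduction. The fallback exchanges electron transfer for a neutral radical chain (Barton reductive decarboxylation). It sets out from 16. Coupling with 1-hydroxypyridine-2(1H)-thione (DCC, CH2Cl2, 0 °C, dark) gives the thiohydroxamate (Barton) ester F2. This is irradiated with a tungsten lamp in toluene in the presence of tert-butyl thiol; the C2 radical takes hydrogen from the thiol, and the route is rejoined at 17.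

Step 7. If the carboxylate is alkylated before the hindered ring B phenoxide, the phenoxide can attack the newly activated ester and re-close the lactone. A phenoxide standing next to an ester can also expel the C2 enolate (retro-Michael), which would racemise C1. The fallback opens the lactone reductively instead of hydrolytically, so that no acyl group is present while the phenoxide is free. It sets out from 13, and LiBH4 (THF, 0 °C to rt) gives the phenol–primary alcohol F3. K2CO3/MOMCl in acetone caps the phenol selectively to give the ring B MOM ether alcohol F4. TEMPO (cat.)/PhI(OAc)2 in MeCN/water oxidises the CH2OH group to the acid, and the route is rejoined at 16, bypassing steps 7 and 8.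

Further compounds
F1 | step 6 | 1-phenylethylammonium (2S,3S)-3-[5-bromo-3-methoxy-2-(methoxymethoxy)phenyl]-2-[2,4-bis(methoxymethoxy)phenyl]-3-[3-methoxy-4-(methoxymethoxy)phenyl]propanoate (amine stereocentre left unspecified in the SMILES) | CC([NH3+])c1ccccc1.COc1cc([C@H]([C@H](C(=O)[O-])c2ccc(OCOC)cc2OCOC)c2cc(Br)cc(OC)c2OCOC)ccc1OCOC
F2 | step 9 | 2-thioxopyridin-1(2H)-yl (2S,3S)-3-[5-bromo-3-methoxy-2-(methoxymethoxy)phenyl]-2-[2,4-bis(methoxymethoxy)phenyl]-3-[3-methoxy-4-(methoxymethoxy)phenyl]propanoate | COc1cc([C@H]([C@H](C(=O)ON2C=CC=CC2=S)c2ccc(OCOC)cc2OCOC)c2cc(Br)cc(OC)c2OCOC)ccc1OCOC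
F3 | step 7 | (2S,3S)-3-(5-bromo-2-hydroxy-3-methoxyphenyl)-2-[2,4-bis(methoxymethoxy)phenyl]-3-[3-methoxy-4-(methoxymethoxy)phenyl]propan-1-ol | COc1cc([C@H]([C@H](CO)c2ccc(OCOC)cc2OCOC)c2cc(Br)cc(OC)c2O)ccc1OCOC
F4 | step 7 | (2S,3S)-3-[5-bromo-3-methoxy-2-(methoxymethoxy)phenyl]-2-[2,4-bis(methoxymethoxy)phenyl]-3-[3-methoxy-4-(methoxymethoxy)phenyl]propan-1-ol | COc1cc([C@H]([C@H](CO)c2ccc(OCOC)cc2OCOC)c2cc(Br)cc(OC)c2OCOC)ccc1OCOC
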